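**Retrosynthetic overview**

- Ring A is numbered C1 (styryl), C2 (H), C3 (OH), C4 (prenyl), C5 (OMe), C6 (prenyl). The styryl carbon C1 is meta to both oxygens and the prenylated C4 lies between them, so ring A is a latent 2-prenyl-5-styrylcyclohexane-1,3-dione.
- Late stage: target 18 from phenol 16 by O-methylation of the C5 oxygen and deallylation of the C3 oxygen; 16 from enone 12 by selenoxide dehydrogenation and tautomerization.
- The C6 prenyl is put in by kinetic α′-alkylation of the allyl vinylogous ester 10 of the mirror-symmetric dione 9.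
- Key disconnection of the carbocycle: C1–C6 (Michael) and C4–C5 (Claisen), leading to dienone 4 and dimethyl malonate 5; 4 comes from cinnamaldehyde 1 and 6-methylhept-5-en-2-one 2 by aldol condensation.
- Ring order: the phenyl ring is bought with 1; ring A is the only ring formed (step 2) and is aromatized in step 7.

Key step: step 2

Assumption: the target has no stereocentre. The sp3 ring centres of 3, 6–10 and 12–14 are transient and are carried as racemates (the expected relative configuration is drawn where one is predicted); step 7 erases all of them. The E styryl geometry comes from 1 and is not touched.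

**Route**

Step 1
Reactants: 1 (E)-cinnamaldehyde; 2 6-methylhept-5-en-2-one
Product: 4 (1E,3E)-9-methyl-1-phenyldeca-1,3,8-trien-5-one, via β-hydroxy ketone 3 (not isolated)
Conditions: 2 (2 equiv), aq. NaOH (cat.), EtOH, 0 °C to rt
Reagents that add atoms: none
Why: Claisen–Schmidt aldol condensation, in which under hydroxide catalysis only the aldol formed at the methyl group of 2 dehydrates readily (E1cB) while the more hindered methylene aldol reverts, cinnamaldehyde cannot self-condense, and the new conjugated C=C should form as the thermodynamic E isomer.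

Step 2
Reactants: 4 (1E,3E)-9-methyl-1-phenyldeca-1,3,8-trien-5-one; 5 dimethyl malonate
Product: 7 methyl 2,4-dioxo-3-(3-methylbut-2-enyl)-6-[(E)-2-phenylethenyl]cyclohexane-1-carboxylate (racemic; enolized), via Michael adduct 6 (not isolated)
Conditions: NaOMe (1.2 equiv), MeOH, reflux; then cold 1 M HCl
Reagents that add atoms: none
Why: Sodium dimethyl malonate adds to the β-carbon of 4 (Michael addition, forming C1–C6 of ring A); proton transfer then places the ketone enolate on the homoprenyl-bearing α′-carbon, which attacks one malonate ester carbonyl and expels methoxide (Claisen condensation, forming C4–C5). The closest known reaction type is the malonate Michael–Claisen annulation of enones to 4-carboalkoxycyclohexane-1,3-diones, which is established for cinnamylidene ketones. The one ring closed is the six-membered carbocycle that becomes ring A, by a favoured 6-(enolendo)-exo-trig attack of the ketone enolate carbon on the ester carbonyl. The sp3 centres created (C1, C3 and C6 of 7) are enolized or epimerizable, form as a racemic mixture and are all erased on aromatization, so none needs control. The step needs 1,4- rather than 1,6-addition: Michael addition is reversible, the δ-carbon is shielded by the phenyl group, and only the 1,4-adduct places an ester where the α′-carbon can close a six-membered ring (the 1,6-adduct could only close an eight-membered one), so irreversible deprotonation of the product dione by methoxide should funnel material to 7.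

Step 3
Reactants: 7 methyl 2,4-dioxo-3-(3-methylbut-2-enyl)-6-[(E)-2-phenylethenyl]cyclohexane-1-carboxylate
Product: 9 2-(3-methylbut-2-enyl)-5-[(E)-2-phenylethenyl]cyclohexane-1,3-dione, via keto acid 8 (not isolated)
Conditions: 2 M aq. NaOH, 80 °C; then 2 M HCl to pH 3–4, 50–60 °C
Reagents that add atoms: none
Why: Saponification of the β-keto ester gives keto acid 8 as its dianion, which on gentle acidification should lose CO2 through the cyclic β-keto acid transition state, the mild pH and temperature being chosen so that the enol of 9 does not cyclize onto its prenyl group.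

Step 4
Reactants: 9 2-(3-methylbut-2-enyl)-5-[(E)-2-phenylethenyl]cyclohexane-1,3-dione
Product: 10 2-(3-methylbut-2-enyl)-5-[(E)-2-phenylethenyl]-3-(prop-2-enyloxy)cyclohex-2-en-1-one (racemic)
Conditions: allyl alcohol, PPh3, DIAD, THF, 0 °C to rt
Reagents that add atoms: allyl alcohol (prop-2-en-1-ol), C=CCO
Why: Mitsunobu O-alkylation of the acidic enol of the 1,3-dione by the allyloxyphosphonium ion, which should favour the enol oxygen over the fully substituted C2, avoids acid that would cyclize the prenyl group, and raises no regiochemical question because the mirror plane of 9 makes its two oxygens equivalent.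

Step 5
Reactants: 10 2-(3-methylbut-2-enyl)-5-[(E)-2-phenylethenyl]-3-(prop-2-enyloxy)cyclohex-2-en-1-one; 11 prenyl bromide (1-bromo-3-methylbut-2-ene)
Product: 12 trans-2,6-bis(3-methylbut-2-enyl)-5-[(E)-2-phenylethenyl]-3-(prop-2-enyloxy)cyclohex-2-en-1-one (racemic)
Conditions: LiN(i-Pr)2 (1.1 equiv), THF, −78 °C; then 11, DMPU, −78 to −20 °C
Reagents that add atoms: none
Why: Stork–Danheiser alkylation, in which kinetic deprotonation of the vinylogous ester occurs at the α′-carbon (C6) beside the free carbonyl and the enolate should be alkylated by the primary allylic bromide anti to the C5 styryl group, giving the trans isomer (of no consequence later).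

Step 6
Reactants: 12 trans-2,6-bis(3-methylbut-2-enyl)-5-[(E)-2-phenylethenyl]-3-(prop-2-enyloxy)cyclohex-2-en-1-one
Product: 13 2,6-bis(3-methylbut-2-enyl)-6-(phenylselanyl)-5-[(E)-2-phenylethenyl]-3-(prop-2-enyloxy)cyclohex-2-en-1-one (racemic; PhSe trans to the styryl group)
Conditions: LiN(i-Pr)2 (1.2 equiv), THF, −78 °C; then PhSeBr, −78 °C
Reagents that add atoms: phenylselenyl bromide, Br[Se]c1ccccc1
Why: A second kinetic α′-deprotonation gives the fully substituted enolate, which should be selenenylated at carbon (Reich–Sharpless α-selenenylation) faster than PhSeBr adds to the alkenes and from the face opposite the C5 styryl group, leaving C5–H cis to selenium as the syn elimination requires.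

Step 7
Reactants: 13 2,6-bis(3-methylbut-2-enyl)-6-(phenylselanyl)-5-[(E)-2-phenylethenyl]-3-(prop-2-enyloxy)cyclohex-2-en-1-one
Product: 16 2,6-bis(3-methylbut-2-enyl)-5-[(E)-2-phenylethenyl]-3-(prop-2-enyloxy)phenol, via selenoxide 14 (not isolated), via cross-conjugated dienone 15 (not isolated)
Conditions: mCPBA (1.0 equiv), CH2Cl2, −78 °C; then i-Pr2NH, −78 °C to rt
Reagents that add atoms: none
Why: Selenium is oxidized at −78 °C far faster than the alkenes are epoxidized, the selenoxide should undergo syn elimination with the cis C5–H on warming to give the cyclohexa-2,5-dienone, and amine-assisted enolization through C4–H then aromatizes it irreversibly to the phenol while the amine also buffers the selenenic acid.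

Step 8
Reactants: 16 2,6-bis(3-methylbut-2-enyl)-5-[(E)-2-phenylethenyl]-3-(prop-2-enyloxy)phenol
Product: 17 1-methoxy-2,6-bis(3-methylbut-2-enyl)-5-[(E)-2-phenylethenyl]-3-(prop-2-enyloxy)benzene
Conditions: MeI, K2CO3, DMF, rt to 40 °C
Reagents that add atoms: iodomethane, CI
Why: Williamson O-methylation of the phenoxide, which should proceed on the di-ortho-substituted phenol with the small electrophile in a polar aprotic solvent and leaves the allyl ether and all alkenes untouched.

Step 9
Reactants: 17 1-methoxy-2,6-bis(3-methylbut-2-enyl)-5-[(E)-2-phenylethenyl]-3-(prop-2-enyloxy)benzene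
Product: 18 chiricanine C, 3-methoxy-2,4-bis(3-methylbut-2-enyl)-5-[(E)-2-phenylethenyl]phenol
Conditions: Pd(PPh3)4 (5 mol %), morpholine, THF, rt
Reagents that add atoms: none
Why: Tsuji–Trost-type deallylation, in which zerovalent palladium ionizes the aryl allyl ether to a π-allyl complex and the phenoxide, morpholine captures the allyl group, and the prenyl and styryl alkenes, which carry no leaving group, should be untouched.

**Compound list**

1 | (E)-cinnamaldehyde | O=C/C=C/c1ccccc1 | starting material
2 | 6-methylhept-5-en-2-one | CC(=O)CCC=C(C)C | starting material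
3 | (1E)-3-hydroxy-9-methyl-1-phenyldeca-1,8-dien-5-one (racemic aldol adduct) | CC(C)=CCCC(=O)CC(O)/C=C/c1ccccc1 | intermediate
4 | (1E,3E)-9-methyl-1-phenyldeca-1,3,8-trien-5-one | CC(C)=CCCC(=O)/C=C/C=C/c1ccccc1 | intermediate
5 | dimethyl malonate | COC(=O)CC(=O)OC | starting material
6 | dimethyl 2-[(1E)-9-methyl-5-oxo-1-phenyldeca-1,8-dien-3-yl]propanedioate (racemic Michael adduct) | COC(=O)C(C(=O)OC)C(/C=C/c1ccccc1)CC(=O)CCC=C(C)C | intermediate
7 | methyl 2,4-dioxo-3-(3-methylbut-2-enyl)-6-[(E)-2-phenylethenyl]cyclohexane-1-carboxylate (racemic; enol tautomers and epimers, drawn as the triketo form) | COC(=O)C1C(=O)C(CC=C(C)C)C(=O)CC1/C=C/c1ccccc1 | intermediate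
8 | 2,4-dioxo-3-(3-methylbut-2-enyl)-6-[(E)-2-phenylethenyl]cyclohexane-1-carboxylic acid (racemic; enolized) | OC(=O)C1C(=O)C(CC=C(C)C)C(=O)CC1/C=C/c1ccccc1 | intermediate
9 | 2-(3-methylbut-2-enyl)-5-[(E)-2-phenylethenyl]cyclohexane-1,3-dione (enolized; drawn as the diketone) | O=C1CC(/C=C/c2ccccc2)CC(=O)C1CC=C(C)C | intermediate
10 | 2-(3-methylbut-2-enyl)-5-[(E)-2-phenylethenyl]-3-(prop-2-enyloxy)cyclohex-2-en-1-one (racemic) | C=CCOC1=C(CC=C(C)C)C(=O)CC(/C=C/c2ccccc2)C1 | intermediate
11 | prenyl bromide (1-bromo-3-methylbut-2-ene) | CC(C)=CCBr | starting material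
12 | trans-2,6-bis(3-methylbut-2-enyl)-5-[(E)-2-phenylethenyl]-3-(prop-2-enyloxy)cyclohex-2-en-1-one (racemic; one enantiomer drawn) | C=CCOC1=C(CC=C(C)C)C(=O)[C@@H](CC=C(C)C)[C@H](/C=C/c2ccccc2)C1 | intermediate
13 | 2,6-bis(3-methylbut-2-enyl)-6-(phenylselanyl)-5-[(E)-2-phenylethenyl]-3-(prop-2-enyloxy)cyclohex-2-en-1-one (racemic; PhSe trans to styryl; one enantiomer drawn) | C=CCOC1=C(CC=C(C)C)C(=O)[C@@](CC=C(C)C)([Se]c2ccccc2)[C@H](/C=C/c2ccccc2)C1 | intermediate
14 | selenoxide of 13 (racemic; mixture of epimers at selenium) | C=CCOC1=C(CC=C(C)C)C(=O)[C@@](CC=C(C)C)([Se](=O)c2ccccc2)[C@H](/C=C/c2ccccc2)C1 | intermediate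
15 | 2,6-bis(3-methylbut-2-enyl)-5-[(E)-2-phenylethenyl]-3-(prop-2-enyloxy)cyclohexa-2,5-dien-1-one | C=CCOC1=C(CC=C(C)C)C(=O)C(CC=C(C)C)=C(/C=C/c2ccccc2)C1 | intermediate
16 | 2,6-bis(3-methylbut-2-enyl)-5-[(E)-2-phenylethenyl]-3-(prop-2-enyloxy)phenol | C=CCOc1cc(/C=C/c2ccccc2)c(CC=C(C)C)c(O)c1CC=C(C)C | intermediate
17 | 1-methoxy-2,6-bis(3-methylbut-2-enyl)-5-[(E)-2-phenylethenyl]-3-(prop-2-enyloxy)benzene | C=CCOc1cc(/C=C/c2ccccc2)c(CC=C(C)C)c(OC)c1CC=C(C)C | intermediate
18 | chiricanine C, 3-methoxy-2,4-bis(3-methylbut-2-enyl)-5-[(E)-2-phenylethenyl]phenol | COc1c(CC=C(C)C)c(O)cc(/C=C/c2ccccc2)c1CC=C(C)C | target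

**Step count and risks**

Total step count: 9. Longest linear sequence: 9 steps (1 to 18).

Most likely to fail, in order:

1. Step 7. The selenoxide may take a hydrogen from the side-chain CH2 of the C6 prenyl group instead of the ring C5–H, giving an exocyclic diene that does not aromatize cleanly, and electrophilic selenium by-products may add to the prenyl alkenes. Fallback: aromatize before C6 carries a side chain, so that only a ring hydrogen is available. The fallback sets out from 10. Treatment with LiN(i-Pr)2 and PhSeBr (THF, −78 °C) should give 2-(3-methylbut-2-enyl)-6-(phenylselanyl)-5-[(E)-2-phenylethenyl]-3-(prop-2-enyloxy)cyclohex-2-en-1-one F1. Oxidation (mCPBA, −78 °C; i-Pr2NH, to rt) and tautomerization should give 2-(3-methylbut-2-enyl)-5-[(E)-2-phenylethenyl]-3-(prop-2-enyloxy)phenol F2. Its sodium phenoxide (NaH, toluene) is then C-prenylated with 11 at the one free ortho position, the classical ortho-selective alkylation of phenoxides in non-polar solvents. The fallback comes back to the route at 16.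

2. Step 2. Claisen closure through the substituted α′-methylene may be slow, so the reversible Michael adduct may drain into 1,6-addition or a second Michael addition. Fallback: close the ring through a methyl ketone and bring in the C4 prenyl afterwards. The fallback sets out from 1. Condensation with acetone (aq. NaOH) gives (3E,5E)-6-phenylhexa-3,5-dien-2-one F3. Annulation with 5 (NaOMe, MeOH, reflux) gives methyl 2,4-dioxo-6-[(E)-2-phenylethenyl]cyclohexane-1-carboxylate F4. Saponification and decarboxylation (aq. NaOH; then HCl) give 5-[(E)-2-phenylethenyl]cyclohexane-1,3-dione F5. C2-alkylation with 11 (aq. KOH, rt) then comes back to the route at 9.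

3. Step 4. Alkylation may occur at C2 instead of at oxygen, giving the 2-allyl-2-prenyl dione. Fallback: replace the alkylation by addition–elimination at C3. The fallback sets out from 9. Oxalyl chloride with catalytic DMF (CH2Cl2, 0 °C) should give 3-chloro-2-(3-methylbut-2-enyl)-5-[(E)-2-phenylethenyl]cyclohex-2-en-1-one F6. Sodium allyloxide (allyl alcohol, NaH, THF, 0 °C) then displaces chloride by conjugate addition–elimination and comes back to the route at 10.

**Further compounds**

F1 | step 7 | 2-(3-methylbut-2-enyl)-6-(phenylselanyl)-5-[(E)-2-phenylethenyl]-3-(prop-2-enyloxy)cyclohex-2-en-1-one (racemic; PhSe trans to styryl) | C=CCOC1=C(CC=C(C)C)C(=O)[C@@H]([Se]c2ccccc2)[C@H](/C=C/c2ccccc2)C1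
F2 | step 7 | 2-(3-methylbut-2-enyl)-5-[(E)-2-phenylethenyl]-3-(prop-2-enyloxy)phenol | C=CCOc1cc(/C=C/c2ccccc2)cc(O)c1CC=C(C)C
F3 | step 2 | (3E,5E)-6-phenylhexa-3,5-dien-2-one | CC(=O)/C=C/C=C/c1ccccc1
F4 | step 2 | methyl 2,4-dioxo-6-[(E)-2-phenylethenyl]cyclohexane-1-carboxylate (racemic; enolized) | COC(=O)C1C(=O)CC(=O)CC1/C=C/c1ccccc1
F5 | step 2 | 5-[(E)-2-phenylethenyl]cyclohexane-1,3-dione | O=C1CC(=O)CC(/C=C/c2ccccc2)C1
F6 | step 4 | 3-chloro-2-(3-methylbut-2-enyl)-5-[(E)-2-phenylethenyl]cyclohex-2-en-1-one (racemic) | ClC1=C(CC=C(C)C)C(=O)CC(/C=C/c2ccccc2)C1
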